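**Retrosynthetic overview**

1. The angelate is put on the 6α-OH late, and the (12Z)-diene is made last by Stille vinylation of a (Z)-13-iodoalkene, which comes from a C12 lactol (ozonolysis of an allyl group on C9).
2. The 6α-OH/8α-OH pair comes from a 7-en-6-one: epoxidation from the α face, reductive C7–O cleavage, then dissolving-metal reduction of the ketone. The absolute configuration is secured by resolution of the diol as its camphanate.
3. Ring B is closed on a preformed ring A: C5–C6 by addition of the ring A alkenyllithium to a cyclobutenone, then C9–C10 by 6π electrocyclisation of the trienolate released when the four-membered ring opens (strain release).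
4. Enabling feature: the ring B carbon C6 bears oxygen and is flanked by C5 and by C7–C8(CH3)–C9. At the enone level the six atoms C10–C5–C6(O)–C7–C8–C9 are the retron of a 3-oxidohexatriene, and C6–C7–C8–C9 map onto a cyclobutenone.
5. Ring order: ring A is bought (2,2,6-trimethylcyclohexanone); a temporary cyclobutene is built and opened; ring B closes in step 4; the epoxide and lactol rings are temporary.

Key step: step 4

Remark on the chemistry: positions are given in labdane numbering (target = 6α-angeloyloxy-(12Z)-labda-12,14-dien-8α-ol, normal series, 5α-H, 9α-H, 10β-CH3). Compounds 4, 6, 7 and 8 are racemic with one stereocentre that is erased in step 4. Compounds 10 and 12 to 16 are racemic and their SMILES show the enantiomer that is carried on after step 8.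

**Route**

Step 1
Reactants: 1 pent-4-enoyl chloride; 2 ethoxyethyne
Product: 4 4-allyl-3-ethoxycyclobut-2-en-1-one, via allylketene 3 (not isolated)
Conditions: Et3N, Et2O, slow addition of 1, 0 °C to rt
Reagents that add atoms: none
Why: Dehydrochlorination gives allylketene, which undergoes the regioselective ketene–alkoxyalkyne [2+2] cycloaddition (nucleophilic alkyne carbon to the ketene carbonyl carbon), the standard entry to 4-substituted 3-ethoxycyclobutenones.

Step 2
Reactants: 4 4-allyl-3-ethoxycyclobut-2-en-1-one
Product: 6 4-allyl-3-methylcyclobut-2-en-1-one, via lithium alkoxide 5 (not isolated)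
Conditions: MeLi, THF, −78 °C; then 1 M HCl, 0 °C to rt
Reagents that add atoms: methyllithium [Li]C; water O
Why: 1,2-Addition to the vinylogous ester carbonyl and acid-mediated hydrolysis with allylic transposition (Stork–Danheiser type) move the carbonyl to the former enol-ether carbon, so the methyl group ends on the alkene (future C8) next to the allyl-bearing carbon (future C9); both diastereomers of 5 converge.

Step 3
Reactants: 7 2,2,6-trimethylcyclohexanone
Product: 8 2,2,6-trimethylcyclohexanone 2,4,6-triisopropylbenzenesulfonylhydrazone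
Conditions: 2,4,6-triisopropylbenzenesulfonohydrazide, HCl (cat.), MeOH, rt
Reagents that add atoms: 2,4,6-triisopropylbenzenesulfonohydrazide CC(C)c1cc(C(C)C)c(S(=O)(=O)NN)c(C(C)C)c1
Why: Acid-catalysed condensation should give the hydrazone with the N–N bond anti to the quaternary carbon, that is syn to the only α-hydrogen, as the Shapiro reaction requires.

Step 4
Reactants: 8 2,2,6-trimethylcyclohexanone 2,4,6-triisopropylbenzenesulfonylhydrazone; 6 4-allyl-3-methylcyclobut-2-en-1-one
Product: 13 rac-14,15,16-trinorlabda-7,12-dien-6-one (5α-H 9α-H 10β-CH3), via alkenyllithium 9 (not isolated), via lithium cyclobutenolate 10 (not isolated), via lithium trienolate 11 (not isolated), via lithium dienolate 12 (not isolated)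
Conditions: s-BuLi (2.0 equiv), THF/TMEDA, −78 °C then 0 °C; 6 in THF, −78 °C, then rt (40 °C if needed); sat. aq NH4Cl, −78 °C
Reagents that add atoms: none
Why: Double deprotonation of 8 with loss of sulfinate and N2 (Shapiro reaction) gives alkenyllithium 9, which adds to the strained carbonyl (C6) of 6 on the face anti to the C9 allyl group; in alkoxide 10 the oxido group drives a conrotatory 4π opening of the C6–C9 bond and, as a strong donor, rotates outward, which forces the ring A alkenyl group on C6 and the allyl group on C9 inward and delivers the 3-oxidohexatriene 11 in the cZc shape; thermal disrotatory 6π electrocyclisation then joins C10 to C9, and protonation of dienolate 12 at C5 gives 13. The closest known reaction type is the addition of alkenyllithium reagents to cyclobutenones with 4π opening/6π closure to cyclohexenones, related to the thermal ring expansion of 4-alkenylcyclobutenones. Ring B is closed in the 6π disrotatory mode from six contiguous sp2 atoms (C10, C5, C6, C7, C8, C9), with the four-membered ring serving as a strained, geometry-defining store for C6 to C9. C10 and C9 are set together by orbital symmetry, because the two inward groups (C20 methyl on C10 and C11 on C9) must end cis, which is the 9α-H/10β-CH3 relationship of the target; C5 is set by protonation from the α face, anti to the C10 and 4β methyl groups, and can be corrected by base equilibration to the trans-fused ketone. The step needs anti addition to the cyclobutenone and outward rotation of the oxido group, secured by the C9 substituent and by donor torquoselectivity, and it needs ring closure to outrun a [1,7]-hydrogen shift in 11, which the oxido acceleration should secure; the product is racemic because 11 is achiral.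

Step 5
Reactants: 13 rac-14,15,16-trinorlabda-7,12-dien-6-one
Product: 14 rac-7α,8α-epoxy-14,15,16-trinorlabd-12-en-6-one
Conditions: 30% H2O2, NaOH (cat.), MeOH, 0 °C, short reaction time
Reagents that add atoms: hydrogen peroxide OO
Why: Weitz–Scheffer nucleophilic epoxidation of the β-methyl enone, in which hydroperoxide should add to C8 from the α face, anti to the axial C10 methyl group that is 1,3-related to the forming bond, so that the C8–O bond is α (future 8α-OH, 8β-CH3).

Step 6
Reactants: 14 rac-7α,8α-epoxy-14,15,16-trinorlabd-12-en-6-one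
Product: 15 rac-8α-hydroxy-14,15,16-trinorlabd-12-en-6-one
Conditions: SmI2 (2.2 equiv), THF/MeOH, −90 °C
Reagents that add atoms: none
Why: Samarium diiodide reduction of an α,β-epoxy ketone cleaves only the C7–O bond α to the carbonyl and gives the β-hydroxy ketone, so the C8–O bond and its configuration are kept.

Step 7
Reactants: 15 rac-8α-hydroxy-14,15,16-trinorlabd-12-en-6-one
Product: 16 rac-14,15,16-trinorlabd-12-ene-6α,8α-diol
Conditions: Li, NH3(l)/THF, t-BuOH (2 equiv), −78 °C; then solid NH4Cl
Reagents that add atoms: none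
Why: Dissolving-metal reduction of the hindered cyclohexanone should give the thermodynamically preferred equatorial 6α-alcohol (hydride reagents would attack from the open α face and give the axial 6β-alcohol, since the β face is shielded by the 4β, 8β and 10β methyl groups), as known for 11-oxo steroids; the isolated terminal alkene is inert.

Step 8
Reactants: 16 rac-14,15,16-trinorlabd-12-ene-6α,8α-diol
Product: 17 8α-hydroxy-14,15,16-trinorlabd-12-en-6α-yl (1S,4R)-camphanate (single diastereomer of the normal series)
Conditions: (1S)-(−)-camphanic chloride, Et3N, DMAP (cat.), CH2Cl2, 0 °C to rt; separation of the two diastereomers by chromatography on silica gel or crystallisation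
Reagents that add atoms: (1S,4R)-camphanic chloride O=C(Cl)[C@@]12CC[C@@](C)(C(=O)O1)C2(C)C
Why: Acylation of the secondary 6α-hydroxyl (the tertiary 8-hydroxyl does not react) with an enantiopure acid chloride gives two diastereomeric esters that are separated, a classical resolution that supplies the absolute configuration the pericyclic key step cannot give.

Step 9
Reactants: 17 8α-hydroxy-14,15,16-trinorlabd-12-en-6α-yl (1S,4R)-camphanate
Product: 18 14,15,16-trinorlabd-12-ene-6α,8α-diol (single enantiomer)
Conditions: KOH, MeOH/H2O, 60 °C; then 1 M HCl to pH 4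
Reagents that add atoms: none
Why: Saponification releases the enantiopure diol and the recoverable resolving acid; no stereocentre is at risk because the diol carries no carbonyl group.

Step 10
Reactants: 18 14,15,16-trinorlabd-12-ene-6α,8α-diol
Product: 21 8α,12-epoxy-13,14,15,16-tetranorlabdane-6α,12-diol (lactol), via ozonide 19 (not isolated), via hydroxy aldehyde 20 (not isolated)
Conditions: O3, CH2Cl2, −78 °C; then PPh3, −78 °C to rt
Reagents that add atoms: ozone [O-][O+]=O
Why: Ozonolysis of the only alkene with reductive work-up gives the C12 aldehyde, which is trapped by the 8α-hydroxyl as the five-membered lactol, a masked aldehyde.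

Step 11
Reactants: 21 8α,12-epoxy-13,14,15,16-tetranorlabdane-6α,12-diol
Product: 22 (12Z)-13-iodo-14,15-dinorlabd-12-ene-6α,8α-diol
Conditions: EtPPh3I, n-BuLi, THF, 0 °C; I2, −78 °C; NaN(SiMe3)2, −78 °C; then 21, −78 to −20 °C (excess ylide)
Reagents that add atoms: ethyltriphenylphosphonium iodide CC[P+](c1ccccc1)(c1ccccc1)c1ccccc1.[I-]; iodine II
Why: Wittig olefination of the lactol through its open hydroxy aldehyde form with the α-iodo ylide (Stork–Zhao-type olefination) should give the trisubstituted (Z)-vinyl iodide under kinetic control, with iodine cis to C11; the excess ylide covers the hydroxyl protons.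

Step 12
Reactants: 22 (12Z)-13-iodo-14,15-dinorlabd-12-ene-6α,8α-diol; 23 angelic acid
Product: 25 (12Z)-8α-hydroxy-13-iodo-14,15-dinorlabd-12-en-6α-yl angelate, via mixed anhydride 24 (not isolated)
Conditions: 23, 2,4,6-trichlorobenzoyl chloride, Et3N, toluene, rt; then 22, toluene, 80 °C (no nucleophilic catalyst)
Reagents that add atoms: none
Why: Esterification through the 2,4,6-trichlorobenzoyl mixed anhydride (Yamaguchi type) should acylate the secondary 6α-hydroxyl in preference to the tertiary one, and leaving out a nucleophilic catalyst avoids the addition–elimination path that isomerises angelates to tiglates.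

Step 13
Reactants: 25 (12Z)-8α-hydroxy-13-iodo-14,15-dinorlabd-12-en-6α-yl angelate
Product: 26 (12Z)-8α-hydroxylabda-12,14-dien-6α-yl (Z)-2-methylbut-2-enoate (target)
Conditions: tributyl(vinyl)stannane, Pd2(dba)3 (cat.), AsPh3, CuI (cat.), NMP, rt, dark
Reagents that add atoms: tributyl(vinyl)stannane C=C[Sn](CCCC)(CCCC)CCCC
Why: Stille coupling of the (Z)-vinyl iodide proceeds with retention of alkene geometry under neutral conditions at room temperature, so the sensitive (12Z)-diene is formed last and the angelate and tertiary alcohol stay untouched.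

**Compound list**

1 | pent-4-enoyl chloride | C=CCCC(=O)Cl | starting material
2 | ethoxyethyne | CCOC#C | starting material
3 | allylketene (penta-1,4-dien-1-one) | C=CCC=C=O | intermediate
4 | 4-allyl-3-ethoxycyclobut-2-en-1-one (racemic) | CCOC1=CC(=O)C1CC=C | intermediate
5 | lithium 4-allyl-3-ethoxy-1-methylcyclobut-2-en-1-olate (diastereomer mixture) | [Li+].[O-]C1(C)C=C(OCC)C1CC=C | intermediate
6 | 4-allyl-3-methylcyclobut-2-en-1-one (racemic) | CC1=CC(=O)C1CC=C | intermediate
7 | 2,2,6-trimethylcyclohexanone (racemic) | CC1CCCC(C)(C)C1=O | starting material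
8 | 2,2,6-trimethylcyclohexanone 2,4,6-triisopropylbenzenesulfonylhydrazone (N–N syn to the CH(CH3) carbon) | CC(C)c1cc(C(C)C)c(S(=O)(=O)N/N=C2\C(C)CCCC2(C)C)c(C(C)C)c1 | intermediate
9 | (2,6,6-trimethylcyclohex-1-en-1-yl)lithium | [Li]C1=C(C)CCCC1(C)C | intermediate
10 | lithium 4-allyl-3-methyl-1-(2,6,6-trimethylcyclohex-1-en-1-yl)cyclobut-2-en-1-olate (racemic; alkenyl group trans to allyl) | [Li+].[O-][C@@]1(C2=C(C)CCCC2(C)C)C=C(C)[C@H]1CC=C | intermediate
11 | lithium (1E,3Z)-3-methyl-1-(2,6,6-trimethylcyclohex-1-en-1-yl)hepta-1,3,6-trien-1-olate (alkenyl group cis to C8 about C6=C7; C11 cis to C7 about C8=C9) | [Li+].[O-]/C(C1=C(C)CCCC1(C)C)=C/C(C)=C\CC=C | intermediate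
12 | lithium 14,15,16-trinorlabda-5,7,12-trien-6-olate (racemic; 9α-H, 10β-CH3) | [Li+].C=CC[C@@H]1[C@@]2(C)CCCC(C)(C)C2=C([O-])C=C1C | intermediate
13 | rac-14,15,16-trinorlabda-7,12-dien-6-one (5α-H, 9α-H, 10β-CH3; trans-fused 4-allyl-3,4a,8,8-tetramethyl-4a,5,6,7,8,8a-hexahydronaphthalen-1(4H)-one, allyl cis to the angular methyl) | C=CC[C@@H]1[C@@]2(C)CCCC(C)(C)[C@@H]2C(=O)C=C1C | intermediate
14 | rac-7α,8α-epoxy-14,15,16-trinorlabd-12-en-6-one | C=CC[C@@H]1[C@@]2(C)CCCC(C)(C)[C@@H]2C(=O)[C@H]3O[C@@]13C | intermediate
15 | rac-8α-hydroxy-14,15,16-trinorlabd-12-en-6-one | C=CC[C@@H]1[C@@]2(C)CCCC(C)(C)[C@@H]2C(=O)C[C@@]1(C)O | intermediate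
16 | rac-14,15,16-trinorlabd-12-ene-6α,8α-diol | C=CC[C@@H]1[C@@]2(C)CCCC(C)(C)[C@@H]2[C@@H](O)C[C@@]1(C)O | intermediate
17 | 8α-hydroxy-14,15,16-trinorlabd-12-en-6α-yl (1S,4R)-4,7,7-trimethyl-3-oxo-2-oxabicyclo[2.2.1]heptane-1-carboxylate (normal-series diastereomer) | C=CC[C@@H]1[C@@]2(C)CCCC(C)(C)[C@@H]2[C@@H](OC(=O)[C@@]34CC[C@@](C)(C(=O)O3)C4(C)C)C[C@@]1(C)O | intermediate
18 | 14,15,16-trinorlabd-12-ene-6α,8α-diol (single enantiomer, normal series) | C=CC[C@@H]1[C@@]2(C)CCCC(C)(C)[C@@H]2[C@@H](O)C[C@@]1(C)O | intermediate
19 | ozonide of 18 (1,2,4-trioxolane at C12; C12 epimers) | C3OC(C[C@@H]1[C@@]2(C)CCCC(C)(C)[C@@H]2[C@@H](O)C[C@@]1(C)O)OO3 | intermediate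
20 | 6α,8α-dihydroxy-13,14,15,16-tetranorlabdan-12-al | O=CC[C@@H]1[C@@]2(C)CCCC(C)(C)[C@@H]2[C@@H](O)C[C@@]1(C)O | intermediate
21 | 8α,12-epoxy-13,14,15,16-tetranorlabdane-6α,12-diol (lactol, both C12 anomers) | OC3C[C@@H]1[C@@]2(C)CCCC(C)(C)[C@@H]2[C@@H](O)C[C@@]1(C)O3 | intermediate
22 | (12Z)-13-iodo-14,15-dinorlabd-12-ene-6α,8α-diol | I/C(C)=C\C[C@@H]1[C@@]2(C)CCCC(C)(C)[C@@H]2[C@@H](O)C[C@@]1(C)O | intermediate
23 | angelic acid, (Z)-2-methylbut-2-enoic acid | C/C=C(/C)C(=O)O | starting material
24 | angelic 2,4,6-trichlorobenzoic anhydride | C/C=C(/C)C(=O)OC(=O)c1c(Cl)cc(Cl)cc1Cl | intermediate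
25 | (12Z)-8α-hydroxy-13-iodo-14,15-dinorlabd-12-en-6α-yl (Z)-2-methylbut-2-enoate | I/C(C)=C\C[C@@H]1[C@@]2(C)CCCC(C)(C)[C@@H]2[C@@H](OC(=O)/C(C)=C\C)C[C@@]1(C)O | intermediate
26 | (12Z)-8α-hydroxylabda-12,14-dien-6α-yl (Z)-2-methylbut-2-enoate (6α-angeloyloxy-cis-abienol) | C=C/C(C)=C\C[C@@H]1[C@@]2(C)CCCC(C)(C)[C@@H]2[C@@H](OC(=O)/C(C)=C\C)C[C@@]1(C)O | target

**Totals**

Total step count: 13. Longest linear sequence: 12 steps (steps 1, 2, 4 to 13 from compound 1; step 3 is the side branch).

**Steps most likely to fail**

Step 4. What may go wrong: proton transfer to the hindered alkenyllithium instead of carbonyl addition, and slow ring closure of the doubly inward-substituted lithium trienolate, so that hydrogen shifts or oligomerisation compete. The fallback sets out from 8 and 6. The addition is run with the less basic organocerium reagent (9 with CeCl3, THF, −78 °C) and the alkoxide 10 is silylated in the flask with Me3SiCl. This gives the isolable [4-allyl-3-methyl-1-(2,6,6-trimethylcyclohex-1-en-1-yl)cyclobut-2-en-1-yl]oxy(trimethyl)silane F1, which is purified and then rearranged under neutral conditions (degassed toluene, 110 to 130 °C, sealed tube). The siloxy group again rotates outward in the 4π opening and the neutral 3-siloxytriene closes in the same disrotatory 6π mode to the trimethylsilyl dienol ether of 13, F2. Mild hydrolysis (1 M HCl, THF, 0 °C) returns to the route at 13. This replaces the one-pot anionic cascade by the thermal ring expansion of an isolated neutral cyclobutene, the type known from 4-alkenylcyclobutenone rearrangements, and separates the addition from the pericyclic events.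

Step 11. What may go wrong: slow opening of the lactol and decomposition of the thermally labile α-iodo ylide before olefination, or erosion of the Z selectivity. The fallback sets out from 21 and builds the diene with phosphonate and methylene chemistry. Still–Gennari olefination (methyl 2-[bis(2,2,2-trifluoroethoxy)phosphoryl]propanoate, KN(SiMe3)2, 18-crown-6, THF, −78 °C) should give methyl (12Z)-6α,8α-dihydroxy-15-norlabd-12-en-14-oate F3. Reduction with i-Bu2AlH (CH2Cl2, −78 °C) gives (12Z)-15-norlabd-12-ene-6α,8α,14-triol F4. MnO2 (CH2Cl2, rt) oxidises only the allylic alcohol to (12Z)-6α,8α-dihydroxy-15-norlabd-12-en-14-al F5. Methylenation (Ph3P=CH2, THF, −78 to 0 °C) gives (12Z)-labda-12,14-diene-6α,8α-diol F6. Acylation of F6 with 23 through mixed anhydride 24 under the conditions of step 12 comes back to the route at 26.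

Step 12. What may go wrong: sluggish acylation of the hindered equatorial 6α-hydroxyl next to the C4 gem-dimethyl group, and isomerisation of the angelate to the tiglate during prolonged heating. The fallback sets out from 22 and builds the Z-alkene of the ester on the molecule. Acylation with the small, saturated 2-[bis(2,2,2-trifluoroethoxy)phosphoryl]propanoic acid (DCC, DMAP, CH2Cl2, rt) gives (12Z)-8α-hydroxy-13-iodo-14,15-dinorlabd-12-en-6α-yl 2-[bis(2,2,2-trifluoroethoxy)phosphoryl]propanoate F7. Still–Gennari olefination of F7 with acetaldehyde (KN(SiMe3)2, 18-crown-6, THF, −78 °C) should give the (Z)-2-methylbut-2-enoate and comes back to the route at 25.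

**Further compounds**

F1 | step 4 | [4-allyl-3-methyl-1-(2,6,6-trimethylcyclohex-1-en-1-yl)cyclobut-2-en-1-yl]oxy(trimethyl)silane (racemic; alkenyl trans to allyl) | C[Si](C)(C)O[C@@]1(C2=C(C)CCCC2(C)C)C=C(C)[C@H]1CC=C
F2 | step 4 | rac-6-(trimethylsilyloxy)-14,15,16-trinorlabda-5,7,12-triene (9α-H, 10β-CH3) | C=CC[C@@H]1[C@@]2(C)CCCC(C)(C)C2=C(O[Si](C)(C)C)C=C1C
F3 | step 11 | methyl (12Z)-6α,8α-dihydroxy-15-norlabd-12-en-14-oate | COC(=O)/C(C)=C\C[C@@H]1[C@@]2(C)CCCC(C)(C)[C@@H]2[C@@H](O)C[C@@]1(C)O
F4 | step 11 | (12Z)-15-norlabd-12-ene-6α,8α,14-triol | OC/C(C)=C\C[C@@H]1[C@@]2(C)CCCC(C)(C)[C@@H]2[C@@H](O)C[C@@]1(C)O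
F5 | step 11 | (12Z)-6α,8α-dihydroxy-15-norlabd-12-en-14-al | O=C/C(C)=C\C[C@@H]1[C@@]2(C)CCCC(C)(C)[C@@H]2[C@@H](O)C[C@@]1(C)O
F6 | step 11 | (12Z)-labda-12,14-diene-6α,8α-diol | C=C/C(C)=C\C[C@@H]1[C@@]2(C)CCCC(C)(C)[C@@H]2[C@@H](O)C[C@@]1(C)O
F7 | step 12 | (12Z)-8α-hydroxy-13-iodo-14,15-dinorlabd-12-en-6α-yl 2-[bis(2,2,2-trifluoroethoxy)phosphoryl]propanoate (epimers at the phosphonate carbon) | I/C(C)=C\C[C@@H]1[C@@]2(C)CCCC(C)(C)[C@@H]2[C@@H](OC(=O)C(C)P(=O)(OCC(F)(F)F)OCC(F)(F)F)C[C@@]1(C)O
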